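**Retrosynthetic overview**
- Last bond: the C18–O ester (Steglich) between a labdane alcohol and a C15 hydroxy acid. The cyclohexane of the acid comes intact from β-cyclogeraniol (carbinol carbon by Sharpless epoxidation, ring C–H by hydroxyl-directed hydrogenation, side-chain methyl centre by Ru–BINAP hydrogenation).
- Labdane core: both carbocycles come from one acyclic epoxy triene in a single Lewis-acid cascade. The C5=C10 alkene opens the oxirane at C4 and closes ring A; C9 of an allylsilane then attacks the C10 cation and closes ring B, the last ring of the route; loss of Me3Si writes the C8=C17 methylene.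
- Enabling feature: in ring B the exocyclic C8=C17 methylene flanks C9 (allylsilane retron) and sits in 1,5-spacing to C5=C10 and C4. The quaternary C4 with CH3 and the C18 CH2O is the retron of an E-2,3-epoxy alcohol; the extra C3–OH is removed afterwards.
- Precursor assembly: geranyl acetate (SeO2, Sharpless epoxidation) to an epoxy allylic bromide; alkylation of the acetyltrimethylsilane enolate; vinyllithium addition/Brook rearrangement/alkylation with a C5 bromo enoate; enol triflate; Me3SiCH2 cross-coupling.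
- Ring order: cyclohexane of the acid (present in the starting material), ring A, ring B.

Key step: step 18

Remark: labdane numbering is used for the diterpene part (C18 = the 4α, equatorial CH2O carbon; C17 = the exocyclic methylene carbon); primed locants refer to the cyclohexane of the acid.
Remark: β-cyclogeraniol, geranyl acetate, acetyltrimethylsilane, methyl (2E)-4-bromo-3-methylbut-2-enoate and vinyllithium solution are taken as purchasable.

**Part A: the hydroxy acid**

Step 1
Reactants: 1 β-cyclogeraniol [(2,6,6-trimethylcyclohex-1-en-1-yl)methanol]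
Product: 2 [(1R,6R)-2,2,6-trimethyl-7-oxabicyclo[4.1.0]heptan-1-yl]methanol
Conditions: Ti(OiPr)4 (1.0 equiv), D-(−)-diethyl tartrate (1.2 equiv), tBuOOH (2 equiv, isooctane), 4 Å MS, CH2Cl2, −20 °C
Reagents that add atoms: tert-butyl hydroperoxide, CC(C)(C)OO
Why: Sharpless asymmetric epoxidation; the allylic hydroxyl binds the titanium tartrate and the D-(−)-tartrate should deliver oxygen to the face that makes both oxirane carbons R, which fixes the future carbinol carbon C2'.

Step 2
Reactants: 2 [(1R,6R)-2,2,6-trimethyl-7-oxabicyclo[4.1.0]heptan-1-yl]methanol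
Product: 3 (1S,6R)-2,2,6-trimethyl-7-oxabicyclo[4.1.0]heptane-1-carbaldehyde
Conditions: Dess–Martin periodinane (1.3 equiv), pyridine, CH2Cl2, 0 °C → rt
Reagents that add atoms: none
Why: Dess–Martin oxidation of the primary alcohol under buffered conditions; the oxirane carbons are untouched (the descriptor at C1 changes by priority only).

Step 3
Reactants: 3 (1S,6R)-2,2,6-trimethyl-7-oxabicyclo[4.1.0]heptane-1-carbaldehyde
Product: 4 (3E)-4-[(1S,6R)-2,2,6-trimethyl-7-oxabicyclo[4.1.0]heptan-1-yl]but-3-en-2-one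
Conditions: Ph3P=CHC(O)CH3 (1.5 equiv), toluene, 90 °C
Reagents that add atoms: 1-(triphenyl-λ5-phosphanylidene)propan-2-one, CC(=O)C=P(c1ccccc1)(c1ccccc1)c1ccccc1
Why: Wittig olefination with a stabilised ylide, which should give the E-enone; the aldehyde α-carbon is quaternary and cannot epimerise.

Step 4
Reactants: 4 (3E)-4-[(1S,6R)-2,2,6-trimethyl-7-oxabicyclo[4.1.0]heptan-1-yl]but-3-en-2-one
Product: 5 4-[(2R)-2-hydroxy-2,6,6-trimethylcyclohexylidene]butan-2-one (alkene isomers)
Conditions: SmI2 (2.2 equiv), THF–MeOH, −78 °C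
Reagents that add atoms: none
Why: reductive opening of a γ,δ-epoxy enone by divalent samarium (two single-electron transfers, C–O cleavage at the γ-carbon, kinetic α-protonation of the dienolate) should give the δ-hydroxy β,γ-unsaturated ketone; the C–O bond at the carbinol carbon is not broken, so its R configuration is kept.

Step 5
Reactants: 5 4-[(2R)-2-hydroxy-2,6,6-trimethylcyclohexylidene]butan-2-one (alkene isomers)
Product: 6 4-[(1R,2R)-2-hydroxy-2,6,6-trimethylcyclohexyl]butan-2-one
Conditions: [Ir(cod)(PCy3)(py)]PF6 (5 mol%), H2 (1 atm), CH2Cl2, 0 °C → rt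
Reagents that add atoms: none
Why: hydroxyl-directed homogeneous hydrogenation; the tertiary allylic alcohol binds the cationic iridium centre, so both alkene isomers should receive hydrogen at the ring carbon on the face of the OH group, which sets C1'–H cis to OH (side chain trans to OH).

Step 6
Reactants: 6 4-[(1R,2R)-2-hydroxy-2,6,6-trimethylcyclohexyl]butan-2-one
Product: 7 methyl (2E)-5-[(1R,2R)-2-hydroxy-2,6,6-trimethylcyclohexyl]-3-methylpent-2-enoate
Conditions: (MeO)2P(O)CH2CO2Me, NaH (2.5 equiv), THF, 0 → 60 °C; the minor Z isomer is removed by chromatography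
Reagents that add atoms: trimethyl phosphonoacetate, COC(=O)CP(=O)(OC)OC
Why: Horner–Wadsworth–Emmons olefination of a methyl ketone, expected to favour the E-enoate (ester trans to the longer chain); the tertiary alkoxide is a spectator.

Step 7
Reactants: 7 methyl (2E)-5-[(1R,2R)-2-hydroxy-2,6,6-trimethylcyclohexyl]-3-methylpent-2-enoate
Product: 8 (2E)-5-[(1R,2R)-2-hydroxy-2,6,6-trimethylcyclohexyl]-3-methylpent-2-enoic acid
Conditions: LiOH (3 equiv), THF–MeOH–H2O, rt; then 1 M HCl to pH 3
Reagents that add atoms: lithium hydroxide, [Li+].[OH-]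
Why: saponification (acyl substitution by hydroxide) leaves the alkene geometry and the tertiary alcohol untouched and frees the carboxylic acid that anchors the hydrogenation catalyst.

Step 8
Reactants: 8 (2E)-5-[(1R,2R)-2-hydroxy-2,6,6-trimethylcyclohexyl]-3-methylpent-2-enoic acid
Product: 9 (3S)-5-[(1R,2R)-2-hydroxy-2,6,6-trimethylcyclohexyl]-3-methylpentanoic acid
Conditions: Ru(OAc)2[(R)-BINAP] (1 mol%), H2 (100 atm), MeOH, rt
Reagents that add atoms: none
Why: carboxylate-directed asymmetric hydrogenation of a β,β-disubstituted acrylic acid with a BINAP–ruthenium dicarboxylate; by analogy with E-configured geranic acid the (R)-ligand should deliver hydrogen to the face that gives the 3S centre.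

**Part B: the labdane alcohol and the union**

Step 9
Reactants: 10 geranyl acetate
Product: 11 (2E,6E)-8-hydroxy-3,7-dimethylocta-2,6-dien-1-yl acetate
Conditions: SeO2 (0.2 equiv), tBuOOH (3 equiv), salicylic acid (0.1 equiv), CH2Cl2, rt
Reagents that add atoms: tert-butyl hydroperoxide, CC(C)(C)OO (terminal oxidant); selenium dioxide, O=[Se]=O (catalytic oxygen carrier)
Why: SeO2-catalysed allylic oxidation (ene reaction, then [2,3]-sigmatropic shift) attacks the E-methyl of the terminal trisubstituted alkene, the other alkene being deactivated by the allylic acetate, so the E-allylic alcohol should form.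

Step 10
Reactants: 11 (2E,6E)-8-hydroxy-3,7-dimethylocta-2,6-dien-1-yl acetate
Product: 12 (2E)-5-[(2S,3S)-3-(hydroxymethyl)-3-methyloxiran-2-yl]-3-methylpent-2-en-1-yl acetate
Conditions: Ti(OiPr)4 (10 mol%), L-(+)-diethyl tartrate (12 mol%), tBuOOH (2 equiv), 4 Å MS, CH2Cl2, −20 °C
Reagents that add atoms: tert-butyl hydroperoxide, CC(C)(C)OO
Why: Sharpless asymmetric epoxidation, chemoselective for the free allylic alcohol; the L-(+)-tartrate should give the (2S,3S)-epoxy alcohol, and the E geometry keeps the CH2OH group trans to the chain on the oxirane.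

Step 11
Reactants: 12 (2E)-5-[(2S,3S)-3-(hydroxymethyl)-3-methyloxiran-2-yl]-3-methylpent-2-en-1-yl acetate
Product: 13 (2E)-5-[(2S,3S)-3-({[tert-butyl(dimethyl)silyl]oxy}methyl)-3-methyloxiran-2-yl]-3-methylpent-2-en-1-yl acetate
Conditions: TBSCl (1.2 equiv), imidazole (2.5 equiv), DMF, 0 °C → rt
Reagents that add atoms: tert-butyldimethylsilyl chloride, C[Si](C)(Cl)C(C)(C)C
Why: silylation of the primary alcohol (substitution at silicon) blocks Payne rearrangement in the next step and gives an ether that cannot take part in the later cationic cascade.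

Step 12
Reactants: 13 (2E)-5-[(2S,3S)-3-({[tert-butyl(dimethyl)silyl]oxy}methyl)-3-methyloxiran-2-yl]-3-methylpent-2-en-1-yl acetate
Product: 14 (2E)-5-[(2S,3S)-3-({[tert-butyl(dimethyl)silyl]oxy}methyl)-3-methyloxiran-2-yl]-3-methylpent-2-en-1-ol
Conditions: K2CO3 (0.2 equiv), MeOH, 0 °C
Reagents that add atoms: none
Why: base-catalysed transesterification removes the acetate; the oxirane and the silyl ether are stable to methoxide at 0 °C.

Step 13
Reactants: 14 (2E)-5-[(2S,3S)-3-({[tert-butyl(dimethyl)silyl]oxy}methyl)-3-methyloxiran-2-yl]-3-methylpent-2-en-1-ol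
Product: 16 (2S,3S)-3-[(3E)-5-bromo-3-methylpent-3-en-1-yl]-2-({[tert-butyl(dimethyl)silyl]oxy}methyl)-2-methyloxirane, via allylic mesylate 15 (not isolated)
Conditions: MsCl (1.2 equiv), Et3N (1.5 equiv), THF, −40 °C; then LiBr (4 equiv), THF, 0 °C
Reagents that add atoms: lithium bromide, [Li+].[Br-]; methanesulfonyl chloride, CS(=O)(=O)Cl (its atoms stay only in intermediate 15)
Why: sulfonylation followed by SN2 displacement with bromide gives the primary allylic bromide without acid, so the alkene geometry and the oxirane should survive.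

Step 14
Reactants: 16 (2S,3S)-3-[(3E)-5-bromo-3-methylpent-3-en-1-yl]-2-({[tert-butyl(dimethyl)silyl]oxy}methyl)-2-methyloxirane; 17 acetyltrimethylsilane
Product: 19 (4E)-7-[(2S,3S)-3-({[tert-butyl(dimethyl)silyl]oxy}methyl)-3-methyloxiran-2-yl]-5-methyl-1-(trimethylsilyl)hept-4-en-1-one, via lithium enolate 18 (not isolated)
Conditions: LiN(iPr)2 (1.05 equiv), 17, THF, −78 °C; then 16, DMPU, −78 → −20 °C
Reagents that add atoms: none
Why: C-alkylation of the kinetic lithium enolate of an acylsilane by a primary allylic bromide (SN2) installs C7 and C8 in one step; the hindered trisubstituted oxirane is not attacked at low temperature.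

Step 15
Reactants: 19 (4E)-7-[(2S,3S)-3-({[tert-butyl(dimethyl)silyl]oxy}methyl)-3-methyloxiran-2-yl]-5-methyl-1-(trimethylsilyl)hept-4-en-1-one; 20 methyl (2E)-4-bromo-3-methylbut-2-enoate
Product: 23 methyl (2E,6Z,10E)-13-[(2S,3S)-3-({[tert-butyl(dimethyl)silyl]oxy}methyl)-3-methyloxiran-2-yl]-3,11-dimethyl-7-[(trimethylsilyl)oxy]trideca-2,6,10-trienoate, via lithium alkoxide 21 (not isolated), via siloxyallyl-lithium 22 (not isolated)
Conditions: CH2=CHLi (1.1 equiv), THF–Et2O, −78 °C; warm to −45 °C; recool to −78 °C, then 20 (1.2 equiv), −78 → −40 °C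
Reagents that add atoms: vinyllithium, [Li]C=C
Why: addition of vinyllithium to the acylsilane, Brook rearrangement (silyl shift from C to O) to a lithium-chelated siloxyallyl anion and γ-alkylation by the allylic bromide (SN2) should give the silyl enol ether with O and the new CH2 cis (6Z), which fixes the later trans relationship of C7 and C11.

Step 16
Reactants: 23 methyl (2E,6Z,10E)-13-[(2S,3S)-3-({[tert-butyl(dimethyl)silyl]oxy}methyl)-3-methyloxiran-2-yl]-3,11-dimethyl-7-[(trimethylsilyl)oxy]trideca-2,6,10-trienoate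
Product: 24 methyl (2E,6Z,10E)-13-[(2S,3S)-3-({[tert-butyl(dimethyl)silyl]oxy}methyl)-3-methyloxiran-2-yl]-3,11-dimethyl-7-{[(trifluoromethyl)sulfonyl]oxy}trideca-2,6,10-trienoate
Conditions: CsF (3 equiv), PhNTf2 (1.5 equiv), DME, rt
Reagents that add atoms: N-phenyl-bis(trifluoromethanesulfonimide), O=S(=O)(N(c1ccccc1)S(=O)(=O)C(F)(F)F)C(F)(F)F
Why: fluoride cleaves the enol Si–O bond and the regiodefined enolate is O-sulfonylated with retention of geometry; the much more robust primary silyl ether should be untouched by the sparingly soluble CsF.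

Step 17
Reactants: 24 methyl (2E,6Z,10E)-13-[(2S,3S)-3-({[tert-butyl(dimethyl)silyl]oxy}methyl)-3-methyloxiran-2-yl]-3,11-dimethyl-7-{[(trifluoromethyl)sulfonyl]oxy}trideca-2,6,10-trienoate
Product: 25 methyl (2E,6Z,10E)-13-[(2S,3S)-3-({[tert-butyl(dimethyl)silyl]oxy}methyl)-3-methyloxiran-2-yl]-3,11-dimethyl-7-[(trimethylsilyl)methyl]trideca-2,6,10-trienoate
Conditions: Me3SiCH2MgCl (1.3 equiv), Pd(PPh3)4 (5 mol%), Et2O, 0 °C
Reagents that add atoms: (trimethylsilylmethyl)magnesium chloride, C[Si](C)(C)C[Mg]Cl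
Why: Kumada coupling of an alkenyl triflate at zerovalent palladium proceeds with retention of alkene geometry and should outrun addition of this hindered Grignard reagent to the methyl ester at 0 °C.

Step 18
Reactants: 25 methyl (2E,6Z,10E)-13-[(2S,3S)-3-({[tert-butyl(dimethyl)silyl]oxy}methyl)-3-methyloxiran-2-yl]-3,11-dimethyl-7-[(trimethylsilyl)methyl]trideca-2,6,10-trienoate
Product: 26 methyl (13E)-18-{[tert-butyl(dimethyl)silyl]oxy}-3β-hydroxylabda-8(17),13-dien-15-oate
Conditions: MeAlCl2 (2.0 equiv), CH2Cl2, −94 → −78 °C; Et3N–MeOH, then aqueous NaHCO3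
Reagents that add atoms: none
Why: MeAlCl2 binds the oxirane oxygen and the C5=C10 alkene opens the epoxide at the tertiary C4 anti to the leaving oxygen (ring A: 6-endo attack of the alkene with endo opening of the oxirane, chair); the C10 cation is then captured by C9 of the allylsilane (ring B, the last ring: 6-endo, chair) and the β-silyl cation at C8 collapses by loss of Me3Si to the C8=C17 methylene, so no proton loss is involved and no alkene isomers can arise. The closest known reaction type is the Lewis-acid-promoted, epoxide-initiated cation–olefin polycyclisation of all-trans epoxy polyenes terminated by an allylsilane. Stereocontrol: the (2S,3S)-oxirane keeps C3 (3β-OH, equatorial) and, through anti opening with the CH2OTBS group trans to the chain, puts C18 equatorial (4α) and the C4 methyl axial; the E C5=C10 alkene gives the trans ring fusion (5α-H, 10β-CH3) by antiperiplanar addition; the allylsilane geometry (C7 trans to C11) puts the side chain equatorial at C9 (9β). Selectivity needed is initiation only at the oxirane and termination only at C8: the conjugated C13=C14 enoate is too electron-poor to join the cascade, the silyl ether does not trap the cations, and the Al–CH3 bond scavenges adventitious acid that would protodesilylate the allylsilane.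

Step 19
Reactants: 26 methyl (13E)-18-{[tert-butyl(dimethyl)silyl]oxy}-3β-hydroxylabda-8(17),13-dien-15-oate
Product: 27 methyl (13E)-18-{[tert-butyl(dimethyl)silyl]oxy}-3β-[(1H-imidazol-1-ylcarbonothioyl)oxy]labda-8(17),13-dien-15-oate
Conditions: 1,1'-thiocarbonyldiimidazole (3 equiv), DMAP (0.2 equiv), 1,2-dichloroethane, 80 °C
Reagents that add atoms: 1,1'-thiocarbonyldiimidazole, S=C(n1ccnc1)n1ccnc1
Why: thioacylation of the hindered equatorial secondary alcohol (addition–elimination at the thiocarbonyl) prepares the radical deoxygenation under neutral conditions; no stereocentre is touched.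

Step 20
Reactants: 27 methyl (13E)-18-{[tert-butyl(dimethyl)silyl]oxy}-3β-[(1H-imidazol-1-ylcarbonothioyl)oxy]labda-8(17),13-dien-15-oate
Product: 28 methyl (13E)-18-{[tert-butyl(dimethyl)silyl]oxy}labda-8(17),13-dien-15-oate
Conditions: Bu3SnH (2 equiv), AIBN (0.2 equiv), toluene, 110 °C
Reagents that add atoms: none
Why: Barton–McCombie deoxygenation (stannyl radical adds to C=S, β-scission gives the secondary C3 radical, hydrogen transfer from Bu3SnH) removes the auxiliary oxygen; the C3 radical cannot reach either alkene across the trans-decalin.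

Step 21
Reactants: 28 methyl (13E)-18-{[tert-butyl(dimethyl)silyl]oxy}labda-8(17),13-dien-15-oate
Product: 29 methyl (13E)-18-hydroxylabda-8(17),13-dien-15-oate
Conditions: Bu4NF (1.5 equiv), THF, rt
Reagents that add atoms: none
Why: fluoride-induced cleavage of the Si–O bond frees the neopentyl primary alcohol; the methyl enoate and the exocyclic alkene are stable to these conditions.

Step 22
Reactants: 29 methyl (13E)-18-hydroxylabda-8(17),13-dien-15-oate; 9 (3S)-5-[(1R,2R)-2-hydroxy-2,6,6-trimethylcyclohexyl]-3-methylpentanoic acid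
Product: 30 methyl (13E)-18-({(3S)-5-[(1R,2R)-2-hydroxy-2,6,6-trimethylcyclohexyl]-3-methylpentanoyl}oxy)labda-8(17),13-dien-15-oate (CNP0174687.1)
Conditions: EDC·HCl (1.5 equiv), DMAP (1.0 equiv), CH2Cl2, rt
Reagents that add atoms: none
Why: Steglich esterification; the carbodiimide-activated acid is passed through the acylpyridinium ion to the primary C18 alcohol, and the hindered tertiary alcohol of 9 should not compete.

**Compound list**
1 | β-cyclogeraniol, (2,6,6-trimethylcyclohex-1-en-1-yl)methanol | CC1=C(CO)C(C)(C)CCC1 | starting material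
2 | [(1R,6R)-2,2,6-trimethyl-7-oxabicyclo[4.1.0]heptan-1-yl]methanol | OC[C@@]12O[C@]1(C)CCCC2(C)C | intermediate
3 | (1S,6R)-2,2,6-trimethyl-7-oxabicyclo[4.1.0]heptane-1-carbaldehyde | O=C[C@@]12O[C@]1(C)CCCC2(C)C | intermediate
4 | (3E)-4-[(1S,6R)-2,2,6-trimethyl-7-oxabicyclo[4.1.0]heptan-1-yl]but-3-en-2-one | CC(=O)/C=C/[C@@]12O[C@]1(C)CCCC2(C)C | intermediate
5 | 4-[(2R)-2-hydroxy-2,6,6-trimethylcyclohexylidene]butan-2-one (alkene isomers) | CC(=O)CC=C1C(C)(C)CCC[C@@]1(C)O | intermediate
6 | 4-[(1R,2R)-2-hydroxy-2,6,6-trimethylcyclohexyl]butan-2-one | CC(=O)CC[C@@H]1C(C)(C)CCC[C@@]1(C)O | intermediate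
7 | methyl (2E)-5-[(1R,2R)-2-hydroxy-2,6,6-trimethylcyclohexyl]-3-methylpent-2-enoate | COC(=O)/C=C(C)/CC[C@@H]1C(C)(C)CCC[C@@]1(C)O | intermediate
8 | (2E)-5-[(1R,2R)-2-hydroxy-2,6,6-trimethylcyclohexyl]-3-methylpent-2-enoic acid | OC(=O)/C=C(C)/CC[C@@H]1C(C)(C)CCC[C@@]1(C)O | intermediate
9 | (3S)-5-[(1R,2R)-2-hydroxy-2,6,6-trimethylcyclohexyl]-3-methylpentanoic acid | OC(=O)C[C@@H](C)CC[C@@H]1C(C)(C)CCC[C@@]1(C)O | intermediate
10 | geranyl acetate | CC(C)=CCC/C(C)=C/COC(C)=O | starting material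
11 | (2E,6E)-8-hydroxy-3,7-dimethylocta-2,6-dien-1-yl acetate | CC(=O)OC/C=C(C)/CC/C=C(C)/CO | intermediate
12 | (2E)-5-[(2S,3S)-3-(hydroxymethyl)-3-methyloxiran-2-yl]-3-methylpent-2-en-1-yl acetate | CC(=O)OC/C=C(C)/CC[C@@H]1O[C@@]1(C)CO | intermediate
13 | (2E)-5-[(2S,3S)-3-({[tert-butyl(dimethyl)silyl]oxy}methyl)-3-methyloxiran-2-yl]-3-methylpent-2-en-1-yl acetate | CC(=O)OC/C=C(C)/CC[C@@H]1O[C@@]1(C)CO[Si](C)(C)C(C)(C)C | intermediate
14 | (2E)-5-[(2S,3S)-3-({[tert-butyl(dimethyl)silyl]oxy}methyl)-3-methyloxiran-2-yl]-3-methylpent-2-en-1-ol | OC/C=C(C)/CC[C@@H]1O[C@@]1(C)CO[Si](C)(C)C(C)(C)C | intermediate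
15 | allylic mesylate, (2E)-5-[(2S,3S)-3-({[tert-butyl(dimethyl)silyl]oxy}methyl)-3-methyloxiran-2-yl]-3-methylpent-2-en-1-yl methanesulfonate | CS(=O)(=O)OC/C=C(C)/CC[C@@H]1O[C@@]1(C)CO[Si](C)(C)C(C)(C)C | intermediate
16 | (2S,3S)-3-[(3E)-5-bromo-3-methylpent-3-en-1-yl]-2-({[tert-butyl(dimethyl)silyl]oxy}methyl)-2-methyloxirane | BrC/C=C(C)/CC[C@@H]1O[C@@]1(C)CO[Si](C)(C)C(C)(C)C | intermediate
17 | acetyltrimethylsilane | CC(=O)[Si](C)(C)C | starting material
18 | lithium enolate, lithium 1-(trimethylsilyl)ethen-1-olate | [Li+].C=C([O-])[Si](C)(C)C | intermediate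
19 | (4E)-7-[(2S,3S)-3-({[tert-butyl(dimethyl)silyl]oxy}methyl)-3-methyloxiran-2-yl]-5-methyl-1-(trimethylsilyl)hept-4-en-1-one | C[Si](C)(C)C(=O)CC/C=C(C)/CC[C@@H]1O[C@@]1(C)CO[Si](C)(C)C(C)(C)C | intermediate
20 | methyl (2E)-4-bromo-3-methylbut-2-enoate | COC(=O)/C=C(C)/CBr | starting material
21 | lithium alkoxide, lithium (6E)-9-[(2S,3S)-3-({[tert-butyl(dimethyl)silyl]oxy}methyl)-3-methyloxiran-2-yl]-7-methyl-3-(trimethylsilyl)nona-1,6-dien-3-olate | [Li+].C=CC([O-])([Si](C)(C)C)CC/C=C(C)/CC[C@@H]1O[C@@]1(C)CO[Si](C)(C)C(C)(C)C | intermediate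
22 | siloxyallyl-lithium, lithium (2Z,6E)-9-[(2S,3S)-3-({[tert-butyl(dimethyl)silyl]oxy}methyl)-3-methyloxiran-2-yl]-7-methyl-3-[(trimethylsilyl)oxy]nona-2,6-dien-1-ide | [Li+].[CH2-]/C=C(O[Si](C)(C)C)/CC/C=C(C)/CC[C@@H]1O[C@@]1(C)CO[Si](C)(C)C(C)(C)C | intermediate
23 | methyl (2E,6Z,10E)-13-[(2S,3S)-3-({[tert-butyl(dimethyl)silyl]oxy}methyl)-3-methyloxiran-2-yl]-3,11-dimethyl-7-[(trimethylsilyl)oxy]trideca-2,6,10-trienoate | COC(=O)/C=C(C)/CC/C=C(O[Si](C)(C)C)/CC/C=C(C)/CC[C@@H]1O[C@@]1(C)CO[Si](C)(C)C(C)(C)C | intermediate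
24 | methyl (2E,6Z,10E)-13-[(2S,3S)-3-({[tert-butyl(dimethyl)silyl]oxy}methyl)-3-methyloxiran-2-yl]-3,11-dimethyl-7-{[(trifluoromethyl)sulfonyl]oxy}trideca-2,6,10-trienoate | COC(=O)/C=C(C)/CC/C=C(OS(=O)(=O)C(F)(F)F)/CC/C=C(C)/CC[C@@H]1O[C@@]1(C)CO[Si](C)(C)C(C)(C)C | intermediate
25 | methyl (2E,6Z,10E)-13-[(2S,3S)-3-({[tert-butyl(dimethyl)silyl]oxy}methyl)-3-methyloxiran-2-yl]-3,11-dimethyl-7-[(trimethylsilyl)methyl]trideca-2,6,10-trienoate | COC(=O)/C=C(C)/CC/C=C(C[Si](C)(C)C)/CC/C=C(C)/CC[C@@H]1O[C@@]1(C)CO[Si](C)(C)C(C)(C)C | intermediate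
26 | methyl (13E)-18-{[tert-butyl(dimethyl)silyl]oxy}-3β-hydroxylabda-8(17),13-dien-15-oate | C=C1CC[C@H]2[C@](C)(CO[Si](C)(C)C(C)(C)C)[C@@H](O)CC[C@]2(C)[C@H]1CC/C(C)=C/C(=O)OC | intermediate
27 | methyl (13E)-18-{[tert-butyl(dimethyl)silyl]oxy}-3β-[(1H-imidazol-1-ylcarbonothioyl)oxy]labda-8(17),13-dien-15-oate | C=C1CC[C@H]2[C@](C)(CO[Si](C)(C)C(C)(C)C)[C@@H](OC(=S)n3ccnc3)CC[C@]2(C)[C@H]1CC/C(C)=C/C(=O)OC | intermediate
28 | methyl (13E)-18-{[tert-butyl(dimethyl)silyl]oxy}labda-8(17),13-dien-15-oate | C=C1CC[C@H]2[C@](C)(CO[Si](C)(C)C(C)(C)C)CCC[C@]2(C)[C@H]1CC/C(C)=C/C(=O)OC | intermediate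
29 | methyl (13E)-18-hydroxylabda-8(17),13-dien-15-oate | C=C1CC[C@H]2[C@](C)(CO)CCC[C@]2(C)[C@H]1CC/C(C)=C/C(=O)OC | intermediate
30 | methyl (13E)-18-({(3S)-5-[(1R,2R)-2-hydroxy-2,6,6-trimethylcyclohexyl]-3-methylpentanoyl}oxy)labda-8(17),13-dien-15-oate (CNP0174687.1) | C=C1CC[C@H]2[C@](C)(COC(=O)C[C@@H](C)CC[C@@H]3C(C)(C)CCC[C@@]3(C)O)CCC[C@]2(C)[C@H]1CC/C(C)=C/C(=O)OC | target

**Step count and risks**
Total step count: 22. Longest linear sequence: 14 steps (steps 9 to 22, from geranyl acetate); the acid branch has 8 steps (steps 1 to 8).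

Steps most likely to fail:

1. Step 18 (key bicyclisation). What may go wrong: protodesilylation of the allylsilane, or interruption of the cascade after ring A, so that ring B closes late and without control of the alkene position. Fallback: set out from silyl enol ether 23 (steps 16 and 17 are then not needed). Treatment with MeAlCl2 (CH2Cl2, −94 °C) uses the silyl enol ether itself as the terminating nucleophile and should give the 8-oxo-17-nor compound F1 with the same ring fusion and C9 configuration. Wittig methylenation (Ph3P=CH2 from Ph3PCH3Br and KOtBu, toluene) then installs C17 and comes back to the route at 26.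

2. Step 15 (three-component union). What may go wrong: attack of the siloxyallyl anion on the ester carbonyl, or deprotonation of the bromo ester, instead of SN2 alkylation; α- instead of γ-alkylation. Fallback (iterative acetoacetate route, which also bypasses step 14): set out from bromide 16.
   - Alkylation of the dianion of methyl acetoacetate (NaH, n-BuLi, THF, 0 °C) gives the β-keto ester F2.
   - NaH and ClP(O)(OEt)2 give the (Z)-enol phosphate F3.
   - Me3SiCH2MgCl with Ni(acac)2 gives the allylsilane ester F4 with retention.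
   - iBu2AlH (−78 °C) gives the allylic alcohol F5.
   - MsCl/Et3N, then LiBr, gives the allylic bromide F6.
   - A second acetoacetate dianion alkylation gives the β-keto ester F7.
   - NaH and ClP(O)(OEt)2 give the enol phosphate F8.
   - Me2CuLi (Et2O, −78 °C) replaces the phosphate by methyl with retention and comes back to the route at 25.

3. Step 5 (directed hydrogenation). What may go wrong: migration of the β,γ-double bond into conjugation with the ketone, or hemiketal formation that masks the directing hydroxyl, before hydrogen is delivered; the ring C–H centre would then be set without control. Fallback: set out from 5. NaBH4 with CeCl3 (MeOH, 0 °C) removes the carbonyl as the homoallylic diol F9; the same iridium-catalysed hydroxyl-directed hydrogenation gives the saturated diol F10; selective oxidation of the secondary alcohol (Dess–Martin periodinane) comes back to the route at 6.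

Further compounds
F1 | step 18 | methyl (13E)-18-{[tert-butyl(dimethyl)silyl]oxy}-3β-hydroxy-8-oxo-17-norlabd-13-en-15-oate | O=C1CC[C@H]2[C@](C)(CO[Si](C)(C)C(C)(C)C)[C@@H](O)CC[C@]2(C)[C@H]1CC/C(C)=C/C(=O)OC
F2 | step 15 | methyl (6E)-9-[(2S,3S)-3-({[tert-butyl(dimethyl)silyl]oxy}methyl)-3-methyloxiran-2-yl]-7-methyl-3-oxonon-6-enoate | COC(=O)CC(=O)CC/C=C(C)/CC[C@@H]1O[C@@]1(C)CO[Si](C)(C)C(C)(C)C
F3 | step 15 | methyl (2Z,6E)-9-[(2S,3S)-3-({[tert-butyl(dimethyl)silyl]oxy}methyl)-3-methyloxiran-2-yl]-3-[(diethoxyphosphoryl)oxy]-7-methylnona-2,6-dienoate | COC(=O)/C=C(OP(=O)(OCC)OCC)/CC/C=C(C)/CC[C@@H]1O[C@@]1(C)CO[Si](C)(C)C(C)(C)C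
F4 | step 15 | methyl (2Z,6E)-9-[(2S,3S)-3-({[tert-butyl(dimethyl)silyl]oxy}methyl)-3-methyloxiran-2-yl]-7-methyl-3-[(trimethylsilyl)methyl]nona-2,6-dienoate | COC(=O)/C=C(C[Si](C)(C)C)/CC/C=C(C)/CC[C@@H]1O[C@@]1(C)CO[Si](C)(C)C(C)(C)C
F5 | step 15 | (2Z,6E)-9-[(2S,3S)-3-({[tert-butyl(dimethyl)silyl]oxy}methyl)-3-methyloxiran-2-yl]-7-methyl-3-[(trimethylsilyl)methyl]nona-2,6-dien-1-ol | OC/C=C(C[Si](C)(C)C)/CC/C=C(C)/CC[C@@H]1O[C@@]1(C)CO[Si](C)(C)C(C)(C)C
F6 | step 15 | (2S,3S)-3-[(3E,7Z)-9-bromo-3-methyl-7-[(trimethylsilyl)methyl]nona-3,7-dien-1-yl]-2-({[tert-butyl(dimethyl)silyl]oxy}methyl)-2-methyloxirane | BrC/C=C(C[Si](C)(C)C)/CC/C=C(C)/CC[C@@H]1O[C@@]1(C)CO[Si](C)(C)C(C)(C)C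
F7 | step 15 | methyl (6Z,10E)-13-[(2S,3S)-3-({[tert-butyl(dimethyl)silyl]oxy}methyl)-3-methyloxiran-2-yl]-11-methyl-3-oxo-7-[(trimethylsilyl)methyl]trideca-6,10-dienoate | COC(=O)CC(=O)CC/C=C(C[Si](C)(C)C)/CC/C=C(C)/CC[C@@H]1O[C@@]1(C)CO[Si](C)(C)C(C)(C)C
F8 | step 15 | methyl (2Z,6Z,10E)-13-[(2S,3S)-3-({[tert-butyl(dimethyl)silyl]oxy}methyl)-3-methyloxiran-2-yl]-3-[(diethoxyphosphoryl)oxy]-11-methyl-7-[(trimethylsilyl)methyl]trideca-2,6,10-trienoate | COC(=O)/C=C(OP(=O)(OCC)OCC)/CC/C=C(C[Si](C)(C)C)/CC/C=C(C)/CC[C@@H]1O[C@@]1(C)CO[Si](C)(C)C(C)(C)C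
F9 | step 5 | 4-[(2R)-2-hydroxy-2,6,6-trimethylcyclohexylidene]butan-2-ol (isomer mixture) | CC(O)CC=C1C(C)(C)CCC[C@@]1(C)O
F10 | step 5 | 4-[(1R,2R)-2-hydroxy-2,6,6-trimethylcyclohexyl]butan-2-ol (epimers at the chain carbinol) | CC(O)CC[C@@H]1C(C)(C)CCC[C@@]1(C)O
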